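The side chain is cut on both sides of a two-carbon unit: the carbinol carbon C1′, bonded to furan ring carbon C4 and to oxygen, and its neighbour C2′H2, bonded to the 2-methylpropenyl carbon C3′, are treated as a vinyl group that is difunctionalised in one operation. A palladium-catalysed enantioselective conjunctive coupling of a furyl(vinyl)boronate with an alkenyl triflate forms the C4–C1′ and C2′–C3′ bonds and sets C1′ as an S carbon–boron centre, which is later oxidised to C–O with retention. The precursor is the pinacol boronate of 2-(2,5-dimethoxyphenyl)furan at ring carbon C4, the quinone ring being masked as its dimethyl ether; vinyllithium and 2-methylprop-1-enyl triflate are its partners.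

Key step: step 5

Remarks on the chemistry (assumptions):
- Halide ions inhibit the cationic palladium intermediate of the key step, so vinyllithium is prepared halide-free from tetravinylstannane and used as a titrated THF solution.
- The ligand antipode named in step 5 is assigned by analogy with aryl migrations. The configuration of the alcohol from step 6 is to be confirmed by Mosher ester analysis before material is committed; the mirror-image ligand is used if the sense proves opposite.
- The ester is made from free 3-methylbut-2-enoic acid with a carbodiimide. The acid chloride with an amine base can pass through a vinylketene and give the deconjugated 3-methylbut-3-enoate.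
- Pinacol is kept on boron so that the furyl boronate and the coupled boronate can be chromatographed.

Step 1
Reactants: 1 2,5-dimethoxybenzoyl chloride; 2 2-(prop-2-yn-1-yloxy)tetrahydro-2H-pyran
Product: 5 2-(2,5-dimethoxyphenyl)-4-iodofuran, via ynone 3 (not isolated), via hydroxy iodoenone 4 (not isolated)
Conditions: PdCl2(PPh3)2 (2 mol %), CuI (4 mol %), Et3N (1.0 equiv), THF, rt, 1 h; then NaI (2 equiv), TsOH·H2O (1.1 equiv), MeOH, rt
Reagents that add atoms: sodium iodide, [Na+].[I-]
Why: A copper-cocatalysed Sonogashira acylation with exactly one equivalent of amine should give ynone 3, to which iodide (far more nucleophilic than the chloride already present) adds at the β-carbon under acid while the same acid transfers the THP group to methanol, and the freed γ-hydroxyl of the E iodoenone 4 closes on the ketone and loses water to the aromatic furan (three-component halofuran synthesis by Michael addition and cyclocondensation), so that iodine must end at C4 and the aryl group at C2; the five-membered hemiketal closure by the free hydroxyl should outpace any attack of the ortho methoxy oxygen.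

Step 2
Reactants: 5 2-(2,5-dimethoxyphenyl)-4-iodofuran
Product: 6 2-[5-(2,5-dimethoxyphenyl)furan-3-yl]-4,4,5,5-tetramethyl-1,3,2-dioxaborolane
Conditions: bis(pinacolato)diboron (1.2 equiv), PdCl2(dppf) (3 mol %; dppf = 1,1'-bis(diphenylphosphino)ferrocene), KOAc (3 equiv), 1,4-dioxane, 80 °C
Reagents that add atoms: bis(pinacolato)diboron, CC1(C)OB(OC1(C)C)B1OC(C)(C)C(C)(C)O1
Why: Miyaura borylation, in which zerovalent palladium inserts into the C–I bond, the acetate-bound palladium transmetalates with the diboron and reductive elimination gives the 3-furyl boronate (a position where furyl boronates are far less prone to protodeboronation than at C2), the weak base KOAc keeping Suzuki homocoupling down.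

Step 3
Reactants: 7 isobutyraldehyde
Product: 8 2-methylprop-1-en-1-yl trifluoromethanesulfonate
Conditions: Tf2O (1.1 equiv), 2,6-di-tert-butyl-4-methylpyridine (1.2 equiv), CH2Cl2, 0 °C to reflux; pentane, filtration, distillation
Reagents that add atoms: trifluoromethanesulfonic anhydride, O=S(=O)(OS(=O)(=O)C(F)(F)F)C(F)(F)F
Why: Enol triflation of an enolisable aldehyde, in which Tf2O triflylates the carbonyl oxygen and the hindered, non-nucleophilic pyridine removes the single α-hydrogen; since the β-carbon carries two methyl groups only one alkene isomer can form.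

Step 4
Reactants: 9 tetravinylstannane
Product: 10 vinyllithium
Conditions: n-BuLi (2.0 equiv), pentane, rt, argon; filtration and pentane wash of the precipitate, dissolution in THF, titration
Reagents that add atoms: n-butyllithium, [Li]CCCC
Why: Tin–lithium exchange (transmetalation) releases the sp2 carbanion and is driven by precipitation of vinyllithium from pentane, which also separates it from the tin residues and gives a halide-free reagent.

Step 5
Reactants: 6 2-[5-(2,5-dimethoxyphenyl)furan-3-yl]-4,4,5,5-tetramethyl-1,3,2-dioxaborolane; 10 vinyllithium; 8 2-methylprop-1-en-1-yl trifluoromethanesulfonate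
Product: 12 (S)-2-{1-[5-(2,5-dimethoxyphenyl)furan-3-yl]-4-methylpent-3-en-1-yl}-4,4,5,5-tetramethyl-1,3,2-dioxaborolane, via lithium furyl(vinyl)boronate 11 (not isolated)
Conditions: 10 (1.0 equiv), THF, 0 °C to rt, 30 min; then 8 (1.2 equiv), Pd(OAc)2 (2 mol %), (Rp,Rp)-1,1'-bis[bis(4-methoxy-3,5-dimethylphenyl)phosphino]-2,2'-bis[(S)-α-(dimethylamino)benzyl]ferrocene (MandyPhos-type ligand, 2.4 mol %), THF, 60 °C, 14 h
Reagents that add atoms: none
Why: Vinyllithium 10 adds to the boron of 6 to give the four-coordinate boronate 11, while zerovalent palladium, formed in the flask from Pd(OAc)2 and the bisphosphine, inserts into the C–O bond of triflate 8 to give a cationic 2-methylprop-1-enyl complex of divalent palladium that coordinates the vinyl π-bond of 11. The furyl group then moves from boron to the boron-bearing vinyl carbon on the face opposite to the metal while palladium bonds the terminal carbon, and C–C reductive elimination joins that CH2 to the alkenyl carbon, so the furan C4–C1′ and C2′–C3′ bonds are made and no ring is closed. The closest known reaction type is the palladium-catalysed enantioselective conjunctive cross-coupling of aryl(vinyl)boron ate complexes with aryl and alkenyl triflates, a metal-induced 1,2-metalate rearrangement. The single new stereocentre C1′ is set by the catalyst alone: the C2-symmetric ferrocenyl bisphosphine fixes which face of the coordinated vinyl group carries palladium, the furyl group arrives anti to it, and the (Rp,Rp) ligand is the antipode expected to give the S boronate. The step needs the 1,2-shift to win over direct furyl transfer to palladium (Suzuki pathway) and over β-hydride loss, which is secured by the saturated boron of 11 (no empty orbital for transmetalation), by the non-coordinating triflate and the halide-free medium that keep palladium cationic and alkene-bound, and by the wide-bite-angle ligand that speeds reductive elimination. The electron-rich 3-furyl group is a good migrating group, and the chain comes out linear because the C2′–C3′ bond is made at the alkenyl carbon of 8 and not through an allyl metal.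

Step 6
Reactants: 12 (S)-2-{1-[5-(2,5-dimethoxyphenyl)furan-3-yl]-4-methylpent-3-en-1-yl}-4,4,5,5-tetramethyl-1,3,2-dioxaborolane
Product: 13 (S)-1-[5-(2,5-dimethoxyphenyl)furan-3-yl]-4-methylpent-3-en-1-ol
Conditions: 30 % aq H2O2, 3 M aq NaOH, THF, 0 °C to rt
Reagents that add atoms: hydrogen peroxide, OO
Why: Boronate oxidation, in which hydroperoxide adds to boron and the carbon migrates from boron to oxygen with retention, so the S C–B centre becomes the S carbinol, while the furan, the trisubstituted alkene and the aryl ethers are inert to alkaline peroxide.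

Step 7
Reactants: 13 (S)-1-[5-(2,5-dimethoxyphenyl)furan-3-yl]-4-methylpent-3-en-1-ol; 14 3-methylbut-2-enoic acid
Product: 15 (S)-1-[5-(2,5-dimethoxyphenyl)furan-3-yl]-4-methylpent-3-en-1-yl 3-methylbut-2-enoate
Conditions: DCC (1.5 equiv), DMAP (0.1 equiv), CH2Cl2, 0 °C to rt
Reagents that add atoms: none
Why: Steglich esterification, in which the O-acylisourea is passed on by DMAP as an acylpyridinium ion to the secondary alcohol; the C1′–O bond is never broken, so the S configuration is kept, and the near-neutral conditions avoid the vinylketene path that deconjugates senecioyl derivatives.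

Step 8
Reactants: 15 (S)-1-[5-(2,5-dimethoxyphenyl)furan-3-yl]-4-methylpent-3-en-1-yl 3-methylbut-2-enoate
Product: 16 (S)-1-[5-(3,6-dioxocyclohexa-1,4-dien-1-yl)furan-3-yl]-4-methylpent-3-en-1-yl 3-methylbut-2-enoate (the target)
Conditions: (NH4)2Ce(NO3)6 (2.5 equiv), MeCN/H2O (2:1), 0 °C, 15 min
Reagents that add atoms: water, O
Why: Oxidative demethylation with tetravalent cerium, in which two one-electron oxidations of the para-dimethoxyarene, ipso attack of water and loss of two molecules of methanol give the 1,4-quinone, a reaction known for aryl- and heteroaryl-substituted dimethoxybenzenes and for prenyl-bearing side chains; a short contact time at 0 °C should spare the furan, which is deactivated once the quinone is formed, and the stereocentre is not touched.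

Compound list
1 | 2,5-dimethoxybenzoyl chloride | COc1ccc(OC)c(C(=O)Cl)c1 | starting material
2 | 2-(prop-2-yn-1-yloxy)tetrahydro-2H-pyran (racemic) | C#CCOC1CCCCO1 | starting material
3 | 1-(2,5-dimethoxyphenyl)-4-(tetrahydro-2H-pyran-2-yloxy)but-2-yn-1-one | COc1ccc(OC)c(C(=O)C#CCOC2CCCCO2)c1 | intermediate (not isolated)
4 | (E)-1-(2,5-dimethoxyphenyl)-4-hydroxy-3-iodobut-2-en-1-one (the isomer able to cyclise, reached by equilibration under acid) | COc1ccc(OC)c(C(=O)/C=C(/I)CO)c1 | intermediate (not isolated)
5 | 2-(2,5-dimethoxyphenyl)-4-iodofuran | COc1ccc(OC)c(-c2cc(I)co2)c1 | intermediate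
6 | 2-[5-(2,5-dimethoxyphenyl)furan-3-yl]-4,4,5,5-tetramethyl-1,3,2-dioxaborolane | COc1ccc(OC)c(-c2cc(B3OC(C)(C)C(C)(C)O3)co2)c1 | intermediate
7 | isobutyraldehyde (2-methylpropanal) | CC(C)C=O | starting material
8 | 2-methylprop-1-en-1-yl trifluoromethanesulfonate | CC(C)=COS(=O)(=O)C(F)(F)F | intermediate
9 | tetravinylstannane | C=C[Sn](C=C)(C=C)C=C | starting material
10 | vinyllithium | [Li]C=C | intermediate
11 | lithium [5-(2,5-dimethoxyphenyl)furan-3-yl](ethenyl)(2,3-dimethylbutane-2,3-diolato)borate | [Li+].C=C[B-]1(OC(C)(C)C(C)(C)O1)c1coc(-c2cc(OC)ccc2OC)c1 | intermediate (not isolated)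
12 | (S)-2-{1-[5-(2,5-dimethoxyphenyl)furan-3-yl]-4-methylpent-3-en-1-yl}-4,4,5,5-tetramethyl-1,3,2-dioxaborolane | CC(C)=CC[C@H](B1OC(C)(C)C(C)(C)O1)c1coc(-c2cc(OC)ccc2OC)c1 | intermediate
13 | (S)-1-[5-(2,5-dimethoxyphenyl)furan-3-yl]-4-methylpent-3-en-1-ol | CC(C)=CC[C@H](O)c1coc(-c2cc(OC)ccc2OC)c1 | intermediate
14 | 3-methylbut-2-enoic acid | CC(C)=CC(=O)O | starting material
15 | (S)-1-[5-(2,5-dimethoxyphenyl)furan-3-yl]-4-methylpent-3-en-1-yl 3-methylbut-2-enoate | CC(C)=CC[C@H](OC(=O)C=C(C)C)c1coc(-c2cc(OC)ccc2OC)c1 | intermediate
16 | (S)-1-[5-(3,6-dioxocyclohexa-1,4-dien-1-yl)furan-3-yl]-4-methylpent-3-en-1-yl 3-methylbut-2-enoate | CC(C)=CC[C@H](OC(=O)C=C(C)C)c1coc(C2=CC(=O)C=CC2=O)c1 | target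

Total step count: 8. Longest linear sequence: 6 steps (steps 1, 2, 5, 6, 7, 8); steps 3 and 4 are one-step side branches.

Steps most likely to fail

Step 5. The furyl group may pass directly from boron to palladium instead of shifting to carbon, the alkylpalladium intermediate may lose a β-hydride, or the face selection may be poor with a heteroaryl migrating group. The fallback uses known chemistry, sets out from 5 and comes back at 13. Iodine–magnesium exchange of 5 with i-PrMgCl·LiCl (THF, 0 °C to rt) should give [5-(2,5-dimethoxyphenyl)furan-3-yl]magnesium chloride F1, which is formylated with DMF to 5-(2,5-dimethoxyphenyl)furan-3-carbaldehyde F2. Brown allylation with (−)-B-allyldiisopinocampheylborane (from (−)-B-methoxydiisopinocampheylborane and allylmagnesium bromide; Et2O, −78 °C; NaOH, H2O2 work-up) is expected to attack the Si face of this aryl-type aldehyde and to give (S)-1-[5-(2,5-dimethoxyphenyl)furan-3-yl]but-3-en-1-ol F3. Cross-metathesis of F3 with excess 2-methylbut-2-ene (second-generation Grubbs catalyst, RuCl2(=CHPh)(H2IMes)(PCy3), CH2Cl2, rt to 40 °C) turns the allyl group into the prenyl group and gives 13, after which steps 7 and 8 follow unchanged.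

Step 8. The one-electron oxidant may attack the electron-rich 2-arylfuran (ring opening to an enedione), or the acidic aqueous medium may ionise the furylic ester, instead of clean oxidative demethylation. The fallback sets out from 5 and comes back at 16; it exchanges the methyl ethers for silyl ethers that come off without an oxidant of high potential.
- BBr3 (CH2Cl2, −78 to 0 °C, argon) demethylates 5 to 2-(4-iodofuran-2-yl)benzene-1,4-diol F4, which is silylated at once (TIPSCl, imidazole, DMF) to 2-[2,5-bis(triisopropylsilyloxy)phenyl]-4-iodofuran F5.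
- The operations of steps 2, 5, 6 and 7 are repeated on this series. Miyaura borylation gives the bis-silyl furyl pinacol boronate F6. Vinyllithium 10 turns it into the bis-silyl lithium furyl(vinyl)boronate F7, which couples with 8 to the bis-silyl S homoallylic boronate F8. Oxidation with NaBO3·4H2O (THF/H2O, rt), chosen to spare the aryl silyl ethers, gives the bis-silyl S alcohol F9. DCC/DMAP esterification with 14 gives the bis-silyl S senecioate F10.
- TBAF buffered with AcOH (THF, 0 °C) frees (S)-1-[5-(2,5-dihydroxyphenyl)furan-3-yl]-4-methylpent-3-en-1-yl 3-methylbut-2-enoate F11, and Ag2O (Et2O, MgSO4, rt) oxidises this hydroquinone to 16.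

Step 1. The three events of the one-pot sequence may not mesh. An incomplete acyl coupling of the electron-rich, ortho-substituted aroyl chloride would carry acid chloride, alkyne dimer and ammonium chloride into the acid stage, where chloride competes with iodide and the halofuran is lost in by-products. The fallback sets out from 2 and comes back at 3, which is then isolated. Deprotonation of 2 with n-BuLi (THF, −78 °C) gives lithium 3-(tetrahydro-2H-pyran-2-yloxy)prop-1-yn-1-ide F12, which adds to commercial 2,5-dimethoxybenzaldehyde to give 1-(2,5-dimethoxyphenyl)-4-(tetrahydro-2H-pyran-2-yloxy)but-2-yn-1-ol F13 (diastereomer mixture, of no consequence). MnO2 (CH2Cl2, rt) oxidises this propargylic, benzylic alcohol to ynone 3. Purified 3 is then treated with NaI and TsOH·H2O in MeOH as in the second half of step 1 and should reach 5 via 4 in a medium free of chloride, copper and palladium.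

Further compounds
F1 | step 5 | [5-(2,5-dimethoxyphenyl)furan-3-yl]magnesium chloride (as its LiCl complex) | COc1ccc(OC)c(-c2cc([Mg]Cl)co2)c1
F2 | step 5 | 5-(2,5-dimethoxyphenyl)furan-3-carbaldehyde | COc1ccc(OC)c(-c2cc(C=O)co2)c1
F3 | step 5 | (S)-1-[5-(2,5-dimethoxyphenyl)furan-3-yl]but-3-en-1-ol | C=CC[C@H](O)c1coc(-c2cc(OC)ccc2OC)c1
F4 | step 8 | 2-(4-iodofuran-2-yl)benzene-1,4-diol | Oc1ccc(O)c(-c2cc(I)co2)c1
F5 | step 8 | 2-[2,5-bis(triisopropylsilyloxy)phenyl]-4-iodofuran | CC(C)[Si](C(C)C)(C(C)C)Oc1ccc(O[Si](C(C)C)(C(C)C)C(C)C)c(-c2cc(I)co2)c1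
F6 | step 8 | 2-{5-[2,5-bis(triisopropylsilyloxy)phenyl]furan-3-yl}-4,4,5,5-tetramethyl-1,3,2-dioxaborolane | CC(C)[Si](C(C)C)(C(C)C)Oc1ccc(O[Si](C(C)C)(C(C)C)C(C)C)c(-c2cc(B3OC(C)(C)C(C)(C)O3)co2)c1
F7 | step 8 | lithium {5-[2,5-bis(triisopropylsilyloxy)phenyl]furan-3-yl}(ethenyl)(2,3-dimethylbutane-2,3-diolato)borate | [Li+].C=C[B-]1(OC(C)(C)C(C)(C)O1)c1coc(-c2cc(O[Si](C(C)C)(C(C)C)C(C)C)ccc2O[Si](C(C)C)(C(C)C)C(C)C)c1
F8 | step 8 | (S)-2-(1-{5-[2,5-bis(triisopropylsilyloxy)phenyl]furan-3-yl}-4-methylpent-3-en-1-yl)-4,4,5,5-tetramethyl-1,3,2-dioxaborolane | CC(C)=CC[C@H](B1OC(C)(C)C(C)(C)O1)c1coc(-c2cc(O[Si](C(C)C)(C(C)C)C(C)C)ccc2O[Si](C(C)C)(C(C)C)C(C)C)c1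
F9 | step 8 | (S)-1-{5-[2,5-bis(triisopropylsilyloxy)phenyl]furan-3-yl}-4-methylpent-3-en-1-ol | CC(C)=CC[C@H](O)c1coc(-c2cc(O[Si](C(C)C)(C(C)C)C(C)C)ccc2O[Si](C(C)C)(C(C)C)C(C)C)c1
F10 | step 8 | (S)-1-{5-[2,5-bis(triisopropylsilyloxy)phenyl]furan-3-yl}-4-methylpent-3-en-1-yl 3-methylbut-2-enoate | CC(C)=CC[C@H](OC(=O)C=C(C)C)c1coc(-c2cc(O[Si](C(C)C)(C(C)C)C(C)C)ccc2O[Si](C(C)C)(C(C)C)C(C)C)c1
F11 | step 8 | (S)-1-[5-(2,5-dihydroxyphenyl)furan-3-yl]-4-methylpent-3-en-1-yl 3-methylbut-2-enoate | CC(C)=CC[C@H](OC(=O)C=C(C)C)c1coc(-c2cc(O)ccc2O)c1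
F12 | step 1 | lithium 3-(tetrahydro-2H-pyran-2-yloxy)prop-1-yn-1-ide | [Li]C#CCOC1CCCCO1
F13 | step 1 | 1-(2,5-dimethoxyphenyl)-4-(tetrahydro-2H-pyran-2-yloxy)but-2-yn-1-ol | COc1ccc(OC)c(C(O)C#CCOC2CCCCO2)c1
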